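**Retrosynthetic overview**
1. The target is cut at the two sp3–sp2 bonds next to the Z-trisubstituted alkenes. Both come from stereoretentive B-alkyl Suzuki couplings onto a 3-bromo-7-(1-hydroxyallyl)-7-methyl-oxepinone: one with a (Z)-dienol (from propargyl alcohol, MeMgBr and vinyl bromide), one with (Z)-3-iodobut-2-en-1-ol (from but-2-yn-1-ol).
2. The oxepinone comes from a Baeyer–Villiger ring expansion of a 2-bromo-6,6-disubstituted cyclohex-2-enone; the quaternary carbon shifts from C to O with retention.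
3. The cyclohexenone comes from one enantioselective anti aldol of the α′-dienolate of 2-bromo-6-methylcyclohex-2-enone with acrolein, which sets both stereocentres.
4. Ring order: the six-membered carbocycle is bought; the only ring-forming event is its expansion to the seven-membered lactone.

Assumption: racemic 6-methylcyclohex-2-en-1-one is taken as a catalogue compound, and the chiral bromoborane of step 4 is a reagent prepared beforehand from the commercial bis-sulfonamide and BBr3.

**Step 1**
Reactants: 1 prop-2-yn-1-ol; 2 bromoethene (vinyl bromide)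
Product: 4 (2Z)-2-methylpenta-2,4-dien-1-ol, via magnesium chelate 3 (not isolated)
Conditions: MeMgBr (2.3 equiv), CuI (10 mol%), THF, −10 °C → rt; then 2 (3 equiv), Pd(PPh3)4 (5 mol%), 0 °C → rt; aq NH4Cl
Reagents that add atoms: methylmagnesium bromide, C[Mg]Br
Why: Copper-catalysed anti-carbomagnesiation of the propargylic alkoxide puts Me on C2 and Mg on C3 cis to CH2O (chelate 3), and Kumada–Corriu coupling with vinyl bromide under zerovalent palladium replaces Mg with retention, so CH2OH and the vinyl group end up cis (Z).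

**Step 2**
Reactants: 5 but-2-yn-1-ol
Product: 7 (2Z)-3-iodobut-2-en-1-ol, via alkenylalanate 6 (not isolated)
Conditions: NaAlH2(OCH2CH2OMe)2 (1.6 equiv), THF, 0 °C → rt; EtOAc; then I2, −78 → 0 °C; aq Na2S2O3
Reagents that add atoms: iodine, I-I
Why: Hydroxyl-directed trans-hydroalumination puts Al on C3 cis to CH2O (cyclic alanate 6) and iodinolysis of the C–Al bond goes with retention, giving the Z vinyl iodide with I cis to CH2OH.

**Step 3**
Reactants: 8 rac-6-methylcyclohex-2-en-1-one
Product: 10 rac-2-bromo-6-methylcyclohex-2-en-1-one, via dibromide 9 (not isolated)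
Conditions: Br2 (1.05 equiv), CH2Cl2, 0 °C; then Et3N (1.6 equiv), 0 °C → rt
Reagents that add atoms: bromine, BrBr
Why: Bromine addition to the enone C=C followed by base-induced loss of HBr from the α,β-dibromide (α-bromination of an enone by addition–elimination) gives the 2-bromoenone and leaves C6 untouched.

**Step 4**
Reactants: 10 rac-2-bromo-6-methylcyclohex-2-en-1-one; 11 prop-2-enal (acrolein)
Product: 15 (6R)-2-bromo-6-[(1R)-1-hydroxyprop-2-en-1-yl]-6-methylcyclohex-2-en-1-one, via lithium dienolate 12 (not isolated), via boron dienolate 13 (not isolated), via boron aldolate 14 (not isolated)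
Conditions: LiN(iPr)2 (1.05 equiv), THF, −78 °C; trans-2-bromo-4,5-diphenyl-1,3-bis(4-tolylsulfonyl)-1,3,2-diazaborolidine (1.2 equiv, in CH2Cl2, the enantiomer selected to give 15), −78 °C; 11 (1.5 equiv), −78 °C; pH 7 buffer, MeOH
Reagents that add atoms: none
Why: Proposed new method: kinetic α′-deprotonation erases the C6 centre and gives the ring-locked, fully substituted cross-conjugated lithium dienolate 12 (Me cis, ring CH2 trans to O), Li-to-B exchange on the C2-symmetric bromoborane gives enol borinate 13, and a Zimmerman–Traxler chair with the vinyl group of acrolein equatorial fixes the anti relationship (ring CH2 anti to OH) while the tolylsulfonyl groups of the selected controller enantiomer are expected to leave the Si face of the enolate carbon open to the Si face of the aldehyde, setting C6 (R) and C1′ (R) together; the closest known reaction type is the Corey diazaborolidine-controlled boron aldol of ketone and ester enol borinates, which has not been shown for tetrasubstituted enolates or for enolates made by transmetalation.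

**Step 5**
Reactants: 15 (6R)-2-bromo-6-[(1R)-1-hydroxyprop-2-en-1-yl]-6-methylcyclohex-2-en-1-one
Product: 16 (7R)-3-bromo-7-[(1R)-1-hydroxyprop-2-en-1-yl]-7-methyl-6,7-dihydro-5H-oxepin-2-one
Conditions: mCPBA (2 equiv), NaHCO3, CH2Cl2, 0 °C → rt
Reagents that add atoms: 3-chloroperoxybenzoic acid, OOC(=O)c1cccc(Cl)c1
Why: Baeyer–Villiger ring expansion: in the Criegee adduct the tertiary C6 migrates to oxygen far better than the electron-poor 2-bromovinyl carbon and does so with retention, the bromoenone C=C is inert to peracid and the monosubstituted vinyl group is the least reactive alkene class, so the six-membered ketone becomes the seven-membered lactone with both stereocentres unchanged.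

**Step 6**
Reactants: 4 (2Z)-2-methylpenta-2,4-dien-1-ol; 16 (7R)-3-bromo-7-[(1R)-1-hydroxyprop-2-en-1-yl]-7-methyl-6,7-dihydro-5H-oxepin-2-one
Product: 18 (7R)-3-[(3Z)-5-hydroxy-4-methylpent-3-en-1-yl]-7-[(1R)-1-hydroxyprop-2-en-1-yl]-7-methyl-6,7-dihydro-5H-oxepin-2-one, via bis-boryl adduct 17 (not isolated)
Conditions: 4 (1.5 equiv), 9-BBN (3.0 equiv), THF, 0 °C → rt; H2O; then 16, Pd(dppf)Cl2 (5 mol%), AsPh3, Cs2CO3, DMF/H2O, rt
Reagents that add atoms: none
Why: 9-BBN takes up the hydroxyl as a borinate and adds only to the terminal vinyl of the diene with boron on the end carbon, and B-alkyl Suzuki–Miyaura coupling of this homoallylic borane with the α-bromo enoate leaves the alkene geometry, the lactone, the free alcohol and the vinyl group untouched.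

**Step 7**
Reactants: 18 (7R)-3-[(3Z)-5-hydroxy-4-methylpent-3-en-1-yl]-7-[(1R)-1-hydroxyprop-2-en-1-yl]-7-methyl-6,7-dihydro-5H-oxepin-2-one; 7 (2Z)-3-iodobut-2-en-1-ol
Product: 20 (7R)-7-[(1R,4Z)-1,6-dihydroxy-4-methylhex-4-en-1-yl]-3-[(3Z)-5-hydroxy-4-methylpent-3-en-1-yl]-7-methyl-6,7-dihydro-5H-oxepin-2-one, via tris-boryl adduct 19 (not isolated)
Conditions: 9-BBN (3.3 equiv), THF, 0 °C → rt; H2O; then 7 (1.5 equiv), Pd(dppf)Cl2 (10 mol%), AsPh3, Cs2CO3, DMF/H2O, rt
Reagents that add atoms: none
Why: 9-BBN hydroborates only the monosubstituted vinyl group (the two hydroxyls ride as borinates; the trisubstituted alkenes and the lactone do not react) and B-alkyl Suzuki–Miyaura coupling with the Z vinyl iodide is stereoretentive, which completes the second Z side chain and gives the target.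

**Compound list**
1 | prop-2-yn-1-ol | C#CCO | starting material
2 | bromoethene (vinyl bromide) | C=CBr | starting material
3 | 4-methyl-2,5-dihydro-1,2-oxamagnesole (cyclic Z-alkenylmagnesium alkoxide) | CC1=C[Mg]OC1 | intermediate
4 | (2Z)-2-methylpenta-2,4-dien-1-ol | OC/C(C)=C\C=C | intermediate
5 | but-2-yn-1-ol | CC#CCO | starting material
6 | sodium 2,2-bis(2-methoxyethoxy)-3-methyl-2,5-dihydro-1,2-oxaluminol-2-uide (cyclic alkenylalanate) | CC1=CCO[Al-]1(OCCOC)OCCOC.[Na+] | intermediate
7 | (2Z)-3-iodobut-2-en-1-ol | C/C(I)=C/CO | intermediate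
8 | rac-6-methylcyclohex-2-en-1-one | CC1CCC=CC1=O | starting material
9 | 2,3-dibromo-6-methylcyclohexan-1-one (racemic diastereomer mixture) | CC1CCC(Br)C(Br)C1=O | intermediate
10 | rac-2-bromo-6-methylcyclohex-2-en-1-one | CC1CCC=C(Br)C1=O | intermediate
11 | prop-2-enal (acrolein) | C=CC=O | starting material
12 | lithium 6-bromo-2-methylcyclohexa-1,5-dien-1-olate | [Li]OC1=C(C)CCC=C1Br | intermediate
13 | trans-2-[(6-bromo-2-methylcyclohexa-1,5-dien-1-yl)oxy]-4,5-diphenyl-1,3-bis(4-tolylsulfonyl)-1,3,2-diazaborolidine (one enantiomer; controller stereocentres left unspecified in the SMILES of 13 and 14) | CC1=C(OB2N(S(=O)(=O)c3ccc(C)cc3)C(c3ccccc3)C(c3ccccc3)N2S(=O)(=O)c2ccc(C)cc2)C(Br)=CCC1 | intermediate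
14 | B-O aldolate of 15 with the trans-diazaborolidine | BrC1=CCC[C@](C)([C@H](OB2N(S(=O)(=O)c3ccc(C)cc3)C(c3ccccc3)C(c3ccccc3)N2S(=O)(=O)c2ccc(C)cc2)C=C)C1=O | intermediate
15 | (6R)-2-bromo-6-[(1R)-1-hydroxyprop-2-en-1-yl]-6-methylcyclohex-2-en-1-one | BrC1=CCC[C@](C)([C@H](O)C=C)C1=O | intermediate
16 | (7R)-3-bromo-7-[(1R)-1-hydroxyprop-2-en-1-yl]-7-methyl-6,7-dihydro-5H-oxepin-2-one | BrC1=CCC[C@](C)([C@H](O)C=C)OC1=O | intermediate
17 | 9-[(3Z)-5-(9-borabicyclo[3.3.1]nonan-9-yloxy)-4-methylpent-3-en-1-yl]-9-borabicyclo[3.3.1]nonane | C/C(COB1C2CCCC1CCC2)=C/CCB1C2CCCC1CCC2 | intermediate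
18 | (7R)-3-[(3Z)-5-hydroxy-4-methylpent-3-en-1-yl]-7-[(1R)-1-hydroxyprop-2-en-1-yl]-7-methyl-6,7-dihydro-5H-oxepin-2-one | C/C(=C/CCC1=CCC[C@](C)([C@H](O)C=C)OC1=O)CO | intermediate
19 | 18 carrying 9-BBN on both oxygens and on the terminal carbon of the former vinyl group | C/C(=C/CCC1=CCC[C@](C)([C@H](OB2C3CCCC2CCC3)CCB2C3CCCC2CCC3)OC1=O)COB1C2CCCC1CCC2 | intermediate
20 | (7R)-7-[(1R,4Z)-1,6-dihydroxy-4-methylhex-4-en-1-yl]-3-[(3Z)-5-hydroxy-4-methylpent-3-en-1-yl]-7-methyl-6,7-dihydro-5H-oxepin-2-one | C/C(=C/CCC1=CCC[C@](C)([C@H](O)CC/C(C)=C\CO)OC1=O)CO | target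

**Totals**
Total steps: 7. Longest linear sequence: 5 (steps 3, 4, 5, 6, 7 from compound 8).

**Three steps most likely to fail**

Step 4 (the proposed new step). Yield, anti selectivity and enantioselectivity are unproven for a tetrasubstituted dienolate. The enantiomer of the controller that delivers 15 is used; the sense must be checked on the first run (Mosher esters). Fallback with known chemistry, setting out from 10 and 11 and coming back at 15: 10 is deprotonated with LiN(iPr)2 alone (THF, −78 °C) and lithium dienolate 12 is treated with 11. The closed lithium transition state gives the anti racemate, that is 15 together with its mirror image (6S)-2-bromo-6-[(1S)-1-hydroxyprop-2-en-1-yl]-6-methylcyclohex-2-en-1-one F1. Sharpless kinetic resolution of this secondary allylic alcohol (Ti(OiPr)4, diisopropyl D-(−)-tartrate, tBuOOH, molecular sieves, CH2Cl2, −20 °C, about 55% conversion) epoxidises F1 to the erythro epoxy alcohol (6S)-2-bromo-6-[(R)-hydroxy[(2S)-oxiran-2-yl]methyl]-6-methylcyclohex-2-en-1-one F2, which is separated, and returns unreacted 15. The D-tartrate is chosen because, by my reading of the Sharpless model, the (S)-carbinol enantiomer is the fast one here (the quaternary carbon outranks vinyl in the descriptor).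

Step 5. The hindered, conjugated ketone may react slowly enough for hydroxyl-assisted epoxidation of the vinyl carbinol to compete. Fallback, setting out from 15 and coming back at 16: the carbinol is silylated (TBSOTf, 2,6-lutidine, CH2Cl2) to (6R)-2-bromo-6-[(1R)-1-(tert-butyldimethylsilyloxy)prop-2-en-1-yl]-6-methylcyclohex-2-en-1-one F3. Its vinyl group is no longer hydroxyl-assisted, so the oxidation can be forced (excess mCPBA, Na2HPO4, 1,2-dichloroethane, 45 °C, radical inhibitor) to give (7R)-3-bromo-7-[(1R)-1-(tert-butyldimethylsilyloxy)prop-2-en-1-yl]-7-methyl-6,7-dihydro-5H-oxepin-2-one F4. HF·pyridine in MeCN then frees 16.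

Step 7. Three boron-bound sites on one molecule and a base-sensitive lactone make the last coupling the most delicate of the known steps. Fallback, setting out from 18 and coming back at 20: both hydroxyls are silylated (Et3SiCl, imidazole, DMF) to (7R)-7-methyl-3-[(3Z)-4-methyl-5-(triethylsilyloxy)pent-3-en-1-yl]-7-[(1R)-1-(triethylsilyloxy)prop-2-en-1-yl]-6,7-dihydro-5H-oxepin-2-one F5. One equivalent of 9-BBN then hydroborates the vinyl group and coupling with 7 under the conditions of step 7 gives (7R)-7-[(1R,4Z)-6-hydroxy-4-methyl-1-(triethylsilyloxy)hex-4-en-1-yl]-7-methyl-3-[(3Z)-4-methyl-5-(triethylsilyloxy)pent-3-en-1-yl]-6,7-dihydro-5H-oxepin-2-one F6. HF·pyridine in THF removes both silyl groups to give 20.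

**Further compounds**
F1 | step 4 | (6S)-2-bromo-6-[(1S)-1-hydroxyprop-2-en-1-yl]-6-methylcyclohex-2-en-1-one | BrC1=CCC[C@@](C)([C@@H](O)C=C)C1=O
F2 | step 4 | (6S)-2-bromo-6-[(R)-hydroxy[(2S)-oxiran-2-yl]methyl]-6-methylcyclohex-2-en-1-one | BrC1=CCC[C@@](C)([C@@H](O)[C@@H]2CO2)C1=O
F3 | step 5 | (6R)-2-bromo-6-[(1R)-1-(tert-butyldimethylsilyloxy)prop-2-en-1-yl]-6-methylcyclohex-2-en-1-one | BrC1=CCC[C@](C)([C@H](O[Si](C)(C)C(C)(C)C)C=C)C1=O
F4 | step 5 | (7R)-3-bromo-7-[(1R)-1-(tert-butyldimethylsilyloxy)prop-2-en-1-yl]-7-methyl-6,7-dihydro-5H-oxepin-2-one | BrC1=CCC[C@](C)([C@H](O[Si](C)(C)C(C)(C)C)C=C)OC1=O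
F5 | step 7 | (7R)-7-methyl-3-[(3Z)-4-methyl-5-(triethylsilyloxy)pent-3-en-1-yl]-7-[(1R)-1-(triethylsilyloxy)prop-2-en-1-yl]-6,7-dihydro-5H-oxepin-2-one | C/C(=C/CCC1=CCC[C@](C)([C@H](O[Si](CC)(CC)CC)C=C)OC1=O)CO[Si](CC)(CC)CC
F6 | step 7 | (7R)-7-[(1R,4Z)-6-hydroxy-4-methyl-1-(triethylsilyloxy)hex-4-en-1-yl]-7-methyl-3-[(3Z)-4-methyl-5-(triethylsilyloxy)pent-3-en-1-yl]-6,7-dihydro-5H-oxepin-2-one | C/C(=C/CCC1=CCC[C@](C)([C@H](O[Si](CC)(CC)CC)CC/C(C)=C\CO)OC1=O)CO[Si](CC)(CC)CC
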